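**Retrosynthetic overview**

- Rings A and C and the (2S) centre at C2 are those of (S)-liquiritigenin 1. The target adds three C5 units on C8, C3' and C5', each ortho to a phenolic oxygen (O7 or O4'), and one of them is closed onto O4' as the 2,2-dimethyl-2H-pyran ring D.
- The C5 donor is made from prenyl bromide 2 and tris(tetra-n-butylammonium) hydrogen diphosphate 3, which give dimethylallyl diphosphate 4.
- Key disconnection: the three aryl–CH2 bonds at C8, C3' and C5'. Two aromatic prenyltransferases, used one after the other in one pot, take 1 and 4 through the mono- and diprenyl stages 5 and 6 to triprenylflavanone 7.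
- Last disconnection: the O4'–CMe2 bond of ring D. DDQ closes it on 7 through ortho-quinone methide 8 to give target 9.
- Ring order: rings A, B and C are bought intact; ring D is the only ring formed, and it is formed last.

Key step: step 2

Remarks: prenyl means 3-methylbut-2-en-1-yl. Compound 4 is drawn as the free acid but is isolated and used as its triammonium salt. Commercial (S)-liquiritigenin is assumed to be enantiopure, which is checked by chiral HPLC before use.

**Route**

Step 1
Reactants: 2 prenyl bromide (1-bromo-3-methylbut-2-ene); 3 tris(tetra-n-butylammonium) hydrogen diphosphate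
Product: 4 dimethylallyl diphosphate (triammonium salt)
Conditions: 3 (2 equiv), MeCN, 0 °C to rt; sulfonated polystyrene cation-exchange resin (NH4+ form), aq. NH4HCO3/iPrOH; lyophilisation; cellulose, iPrOH/MeCN/aq. NH4HCO3
Reagents that add atoms: tris(tetra-n-butylammonium) hydrogen diphosphate 3, CCCC[N+](CCCC)(CCCC)CCCC.CCCC[N+](CCCC)(CCCC)CCCC.CCCC[N+](CCCC)(CCCC)CCCC.OP(=O)([O-])OP(=O)([O-])[O-]
Why: SN2 displacement of the primary allylic bromide by the hydrogen diphosphate trianion in MeCN is the standard preparation of allylic diphosphates; excess 3 should keep the product from being alkylated a second time, and the mildly basic ammonium buffer protects the acid-labile allylic diphosphate.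

Step 2
Reactants: 1 (S)-liquiritigenin; 4 dimethylallyl diphosphate
Product: 7 (2S)-7,4'-dihydroxy-8,3',5'-triprenylflavanone, via 8-prenylliquiritigenin 5 (not isolated), via 8,3'-diprenylliquiritigenin 6 (not isolated)
Conditions: flavanone 8-dimethylallyltransferase (Sophora flavescens SfN8DT-1 type, recombinant yeast microsomes), 4 (2 equiv), MgCl2 (10 mM), Tris-HCl pH 7.5, DMSO (5%), 30 °C, N2; then NovQ (Streptomyces ABBA-fold prenyltransferase, from E. coli), 4 (3 equiv, in portions), 30 °C; EtOAc extraction
Reagents that add atoms: dimethylallyl diphosphate 4, CC(C)=CCOP(=O)(O)OP(=O)(O)O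
Why: Proposed new method: a flavanone 8-dimethylallyltransferase and a ring B ortho-prenyltransferase are used one after the other in a single vessel to place three C5 units on one flavanone, which has not been shown; the closest known reactions are the C8 dimethylallylation of naringenin and liquiritigenin by the membrane-bound plant enzyme and the ortho C-prenylation of 4-hydroxyphenyl substrates, flavonoid ring B among them, by soluble ABBA-fold enzymes. Each enzyme ionises the C–O bond of 4 (the diphosphate is held by Mg2+ on the aspartate-rich motifs of the first enzyme and by lysine and arginine side chains in the second) to a dimethylallyl cation lying over the bound phenol, whose ortho carbon attacks the CH2 end in a Friedel–Crafts alkylation before an active-site base removes the ring proton. Three aryl–CH2 bonds form, no ring closes and no stereocentre is created; the (2S) centre of 1 is only carried through, which the near-neutral aqueous medium at 30 °C should allow because opening of ring C to the chalcone needs base. The step needs C8 over C6, carbon over oxygen and the linear over the tert-prenyl isomer, all of which rest on how each active site holds the cation against the phenol and not on the intrinsic reactivity of the substrate; the 8-transferase is given unsubstituted 1 first, the substrate type it is known to accept. On ring B the local twofold symmetry of the 4-hydroxyphenyl group makes C3' and C5' the same position, so 6 is a single compound, and in 6 the only carbon left ortho to O4' is C5', which should be reached by binding the ring turned over, with the now more electron-rich 2-alkylphenol as the nucleophile.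

Step 3
Reactants: 7 (2S)-7,4'-dihydroxy-8,3',5'-triprenylflavanone
Product: 9 (2S)-7-hydroxy-8-prenyl-2-(2,2-dimethyl-8-prenyl-2H-chromen-6-yl)chroman-4-one (the target), via ortho-quinone methide 8 (not isolated)
Conditions: DDQ (1.0 equiv, added slowly), toluene, 0 °C to rt
Reagents that add atoms: none
Why: DDQ dehydrogenation of an ortho-prenylphenol to the ortho-quinone methide followed by oxa-6π electrocyclisation is the standard entry to 2,2-dimethyl-2H-chromenes, and the electron-rich 2,6-dialkylphenol of ring B should be oxidised before the 7-hydroxyl, which is deactivated by conjugation with the C4 ketone, while the second ring B prenyl group has no free phenol once O4' is in ring D and C2 is not touched.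

**Compound list**

1 | (S)-liquiritigenin, (2S)-7,4'-dihydroxyflavanone | O=C1C[C@@H](c3ccc(O)cc3)Oc2cc(O)ccc12 | starting material
2 | prenyl bromide, 1-bromo-3-methylbut-2-ene | CC(C)=CCBr | starting material
3 | tris(tetra-n-butylammonium) hydrogen diphosphate | CCCC[N+](CCCC)(CCCC)CCCC.CCCC[N+](CCCC)(CCCC)CCCC.CCCC[N+](CCCC)(CCCC)CCCC.OP(=O)([O-])OP(=O)([O-])[O-] | starting material
4 | dimethylallyl diphosphate (drawn as the free acid, handled as the triammonium salt) | CC(C)=CCOP(=O)(O)OP(=O)(O)O | intermediate
5 | (2S)-7,4'-dihydroxy-8-prenylflavanone (8-prenylliquiritigenin) | O=C1C[C@@H](c3ccc(O)cc3)Oc2c(CC=C(C)C)c(O)ccc12 | intermediate (not isolated)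
6 | (2S)-7,4'-dihydroxy-8,3'-diprenylflavanone (8,3'-diprenylliquiritigenin) | O=C1C[C@@H](c3ccc(O)c(CC=C(C)C)c3)Oc2c(CC=C(C)C)c(O)ccc12 | intermediate (not isolated)
7 | (2S)-7,4'-dihydroxy-8,3',5'-triprenylflavanone | O=C1C[C@@H](c3cc(CC=C(C)C)c(O)c(CC=C(C)C)c3)Oc2c(CC=C(C)C)c(O)ccc12 | intermediate
8 | ortho-quinone methide of 7: ring B as a cyclohexa-2,5-dienone with C4'=O, a (Z)-3-methylbut-2-enylidene group on C3' and the prenyl group on C5'; (2S) | O=C1C[C@@H](C3=C\C(=C\C=C(C)C)C(=O)C(CC=C(C)C)=C3)Oc2c(CC=C(C)C)c(O)ccc12 | intermediate (not isolated)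
9 | (2S)-7-hydroxy-8-prenyl-2-(2,2-dimethyl-8-prenyl-2H-chromen-6-yl)chroman-4-one, CNP0110366.1 | CC(C)=CCc1cc([C@@H]2CC(=O)c3ccc(O)c(CC=C(C)C)c3O2)cc2c1OC(C)(C)C=C2 | target

**Step count**

Total steps: 3. Longest linear sequence: 3 steps (2 → 4 → 7 → 9); compound 1 enters at step 2.

**Steps most likely to fail**

1. Step 2 (the step proposed as new). The sequence may stall after one or two transfers if the ring B enzyme does not accept the turned-over monoprenyl ring. The dimethylallyl cation may also be delivered to O4', O7 or C6 instead of the intended carbons.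

   Fallback by known chemistry, setting out from prenyl bromide 2 and returning to the route at 7:
   - Compound 2 C-alkylates two purchased phenols as their phenoxides in aqueous KOH. 2,4-Dihydroxyacetophenone should give 2,4-dihydroxy-3-prenylacetophenone F1, and 4-hydroxybenzaldehyde (2 equiv of 2) should give 4-hydroxy-3,5-diprenylbenzaldehyde F3; each is separated from its regio- and O-alkylated isomers by chromatography.
   - MOMCl/K2CO3 in acetone protects the non-chelated 4-hydroxyl of F1 to give 2-hydroxy-4-(methoxymethoxy)-3-prenylacetophenone F2. MOMCl/NaH in DMF converts F3 into 4-(methoxymethoxy)-3,5-diprenylbenzaldehyde F4.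
   - Claisen–Schmidt condensation of F2 with F4 (KOH, EtOH, rt) should give (E)-2'-hydroxy-4,4'-bis(methoxymethoxy)-3,5,3'-triprenylchalcone F5.
   - Dilute HCl in MeOH removes both MOM groups to give (E)-2',4,4'-trihydroxy-3,5,3'-triprenylchalcone F6.
   - NaOAc in refluxing EtOH closes ring C by intramolecular oxa-Michael addition to racemic 7,4'-dihydroxy-8,3',5'-triprenylflavanone F7.
   - Preparative HPLC on an amylose tris(3,5-dimethylphenylcarbamate) phase separates 7 from (2R)-7,4'-dihydroxy-8,3',5'-triprenylflavanone F8, which can be returned to the NaOAc equilibration.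

2. Step 3. Oxidation may not stop at ring B: the 7-hydroxyl and the 8-prenyl group can cyclise in the same way, and hydride loss from C2 can lead to dehydrogenation of ring C.

   Fallback, setting out from 7 and returning at 9:
   - TBSCl (1.05 equiv) and imidazole in CH2Cl2 at 0 °C should silylate the more acidic and less hindered 7-hydroxyl, leaving the 4'-hydroxyl (flanked by two prenyl groups) free. This gives (2S)-7-(tert-butyldimethylsilyloxy)-4'-hydroxy-8,3',5'-triprenylflavanone F9.
   - DDQ in toluene can then cyclise only on ring B, giving (2S)-7-(tert-butyldimethylsilyloxy)-8-prenyl-2-(2,2-dimethyl-8-prenyl-2H-chromen-6-yl)chroman-4-one F10.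
   - HF·pyridine in THF at 0 °C removes the silyl group without base and should give 9.

3. Step 1. The allylic diphosphate may ionise and hydrolyse during ion exchange and concentration, or the diphosphate may be alkylated at both ends.

   Fallback, setting out from 2 and returning at 4, in which the P–O–P bond is built stepwise under anhydrous, non-acidic conditions:
   - Compound 2 is displaced by tetra-n-butylammonium dihydrogen phosphate in MeCN to give dimethylallyl phosphate F11.
   - F11 is activated with 1,1'-carbonyldiimidazole in DMF to give dimethylallyl phosphorimidazolide F12.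
   - F12 is coupled with tributylammonium phosphate in DMF to give 4 after ammonium ion exchange.

**Further compounds**

F1 | step 2 | 2,4-dihydroxy-3-prenylacetophenone | CC(=O)c1ccc(O)c(CC=C(C)C)c1O
F2 | step 2 | 2-hydroxy-4-(methoxymethoxy)-3-prenylacetophenone | CC(=O)c1ccc(OCOC)c(CC=C(C)C)c1O
F3 | step 2 | 4-hydroxy-3,5-diprenylbenzaldehyde | O=Cc1cc(CC=C(C)C)c(O)c(CC=C(C)C)c1
F4 | step 2 | 4-(methoxymethoxy)-3,5-diprenylbenzaldehyde | O=Cc1cc(CC=C(C)C)c(OCOC)c(CC=C(C)C)c1
F5 | step 2 | (E)-2'-hydroxy-4,4'-bis(methoxymethoxy)-3,5,3'-triprenylchalcone | COCOc1ccc(C(=O)/C=C/c2cc(CC=C(C)C)c(OCOC)c(CC=C(C)C)c2)c(O)c1CC=C(C)C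
F6 | step 2 | (E)-2',4,4'-trihydroxy-3,5,3'-triprenylchalcone | Oc1ccc(C(=O)/C=C/c2cc(CC=C(C)C)c(O)c(CC=C(C)C)c2)c(O)c1CC=C(C)C
F7 | step 2 | racemic 7,4'-dihydroxy-8,3',5'-triprenylflavanone | O=C1CC(c3cc(CC=C(C)C)c(O)c(CC=C(C)C)c3)Oc2c(CC=C(C)C)c(O)ccc12
F8 | step 2 | (2R)-7,4'-dihydroxy-8,3',5'-triprenylflavanone | O=C1C[C@H](c3cc(CC=C(C)C)c(O)c(CC=C(C)C)c3)Oc2c(CC=C(C)C)c(O)ccc12
F9 | step 3 | (2S)-7-(tert-butyldimethylsilyloxy)-4'-hydroxy-8,3',5'-triprenylflavanone | O=C1C[C@@H](c3cc(CC=C(C)C)c(O)c(CC=C(C)C)c3)Oc2c(CC=C(C)C)c(O[Si](C)(C)C(C)(C)C)ccc12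
F10 | step 3 | (2S)-7-(tert-butyldimethylsilyloxy)-8-prenyl-2-(2,2-dimethyl-8-prenyl-2H-chromen-6-yl)chroman-4-one | CC(C)=CCc1cc([C@@H]2CC(=O)c3ccc(O[Si](C)(C)C(C)(C)C)c(CC=C(C)C)c3O2)cc2c1OC(C)(C)C=C2
F11 | step 1 | dimethylallyl phosphate | CC(C)=CCOP(=O)(O)O
F12 | step 1 | dimethylallyl phosphorimidazolide | CC(C)=CCOP(=O)(O)n1ccnc1
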